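**Plan** (atoms numbered from the carboxyl carbon C1; ring = C3, C4, C5, O2 on C3, O1 on C5; phenyl on C17)
1. Cuts: the C1 acid goes back to a vinyl group C2=C1; C12=C13 is cut (Julia–Kocienski); O1–C5 and O2–C3 are cut with loss of O2 and re-formation of a C3–C5 bond; then C4 (methylene transfer to C3=C5), C3=C5 (olefination), C7–CH3 (conjugate addition) and C6=C7 (Wittig).
2. Enabling feature: the peroxide-bearing carbons C3 and C5 flank the lone ring methylene C4, so the dioxolane is a C3–C4–C5 cyclopropane with O2 in place of the C3–C5 bond, and the C2–C1 arm on C3 is a vinyl group that lets a radical open that bond.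
3. Forward: the C5–C12 chain is built first, then C3/C2, C4 and C1 are added; the dioxolane, the only ring, closes in step 10; the C13–C17 styrenyl piece is joined next and C1 is oxidised last.
4. Stereochemistry: C7 by ligand-controlled copper-catalysed methyl addition; C3 and C5 in the radical closure (weak substrate control, isomer separation); 12E from the Julia–Kocienski step, 16E from the purchased pentenol.

Key step: step 10

Remark: the radical closure is assumed to give all four C3/C5 diastereomers of the dioxolane with little bias; only the (3S,5R) isomer 14 is carried on, assigned by NOE across the ring and by comparison of 25 with the natural acid.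
Remark: the C3 descriptor changes between S and R along the route (22, 23) only because the CIP priority of the C2 arm changes; the spatial arrangement stays the same.

Step 1
Reactants: 1 hexane-1,6-diol
Product: 2 6-[(tert-butyldiphenylsilyl)oxy]hexan-1-ol
Conditions: NaH (1.0 equiv), THF, rt; then TBDPSCl (1.0 equiv), rt
Reagents that add atoms: tert-butyl(chloro)diphenylsilane, CC(C)(C)[Si](Cl)(c1ccccc1)c1ccccc1
Why: O-silylation of the sparingly soluble monosodium alkoxide of a symmetrical diol should stop at the mono-ether.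

Step 2
Reactants: 2 6-[(tert-butyldiphenylsilyl)oxy]hexan-1-ol
Product: 3 6-[(tert-butyldiphenylsilyl)oxy]hexanal
Conditions: Dess–Martin periodinane, CH2Cl2, 0 °C to rt
Reagents that add atoms: none
Why: Dess–Martin oxidation takes a primary alcohol to the aldehyde without over-oxidation and leaves the silyl ether untouched.

Step 3
Reactants: 3 6-[(tert-butyldiphenylsilyl)oxy]hexanal; 4 1-(triphenylphosphoranylidene)propan-2-one
Product: 5 (3E)-9-[(tert-butyldiphenylsilyl)oxy]non-3-en-2-one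
Conditions: CH2Cl2, 40 °C
Reagents that add atoms: none
Why: Wittig olefination with a stabilised acyl ylide forms C6=C7 and gives the E-enone.

Step 4
Reactants: 5 (3E)-9-[(tert-butyldiphenylsilyl)oxy]non-3-en-2-one
Product: 6 (4R)-9-[(tert-butyldiphenylsilyl)oxy]-4-methylnonan-2-one
Conditions: CuBr·SMe2 (5 mol %), 1-[2-(diphenylphosphino)ferrocenyl]ethyldicyclohexylphosphine (C36H44FeP2, 6 mol %, the enantiomer that sends methyl to the Re face of C4 of 5), MeMgBr, t-BuOMe, −75 °C
Reagents that add atoms: methylmagnesium bromide, C[Mg]Br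
Why: Copper-catalysed enantioselective conjugate addition of a Grignard reagent to an acyclic E-enone with a ferrocenyl diphosphine is established for alkyl methyl ketones, and the ligand alone sets C7 as R by delivering methyl to the Re face of the β-carbon.

Step 5
Reactants: 6 (4R)-9-[(tert-butyldiphenylsilyl)oxy]-4-methylnonan-2-one; 7 triethyl 2-phosphonopropionate
Product: 8 ethyl (5R)-10-[(tert-butyldiphenylsilyl)oxy]-2,3,5-trimethyldec-2-enoate (E/Z mixture)
Conditions: 7, NaH, THF, 0 °C; then 6, reflux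
Reagents that add atoms: none
Why: Horner–Wadsworth–Emmons olefination of a methyl ketone with an α-methyl phosphonate anion builds the tetrasubstituted C3=C5 alkene, whose geometry is irrelevant because both isomers converge in step 10, and C7 is not enolisable.

Step 6
Reactants: 8 ethyl (5R)-10-[(tert-butyldiphenylsilyl)oxy]-2,3,5-trimethyldec-2-enoate
Product: 9 (5R)-10-[(tert-butyldiphenylsilyl)oxy]-2,3,5-trimethyldec-2-en-1-ol (E/Z mixture)
Conditions: iBu2AlH, CH2Cl2, −78 to 0 °C; aq. KNaC4H4O6 (potassium sodium tartrate)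
Reagents that add atoms: none
Why: 1,2-Reduction of an α,β-unsaturated ester with iBu2AlH gives the allylic alcohol that directs the cyclopropanation.

Step 7
Reactants: 9 (5R)-10-[(tert-butyldiphenylsilyl)oxy]-2,3,5-trimethyldec-2-en-1-ol
Product: 10 {2-[(2R)-7-[(tert-butyldiphenylsilyl)oxy]-2-methylheptyl]-1,2-dimethylcyclopropyl}methanol (all cyclopropane diastereomers)
Conditions: Et2Zn, CH2I2, CH2Cl2, 0 °C to rt
Reagents that add atoms: diiodomethane, ICI
Why: Hydroxyl-directed Simmons–Smith cyclopropanation is fast on electron-rich, fully substituted allylic alcohols and installs C4, and the new ring stereocentres need no control because step 10 erases them.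

Step 8
Reactants: 10 {2-[(2R)-7-[(tert-butyldiphenylsilyl)oxy]-2-methylheptyl]-1,2-dimethylcyclopropyl}methanol
Product: 11 2-[(2R)-7-[(tert-butyldiphenylsilyl)oxy]-2-methylheptyl]-1,2-dimethylcyclopropane-1-carbaldehyde (all cyclopropane diastereomers)
Conditions: Dess–Martin periodinane, CH2Cl2, rt
Reagents that add atoms: none
Why: Dess–Martin oxidation of the neopentyl-type cyclopropylmethanol gives an aldehyde with no α-hydrogen, so nothing can enolise.

Step 9
Reactants: 11 2-[(2R)-7-[(tert-butyldiphenylsilyl)oxy]-2-methylheptyl]-1,2-dimethylcyclopropane-1-carbaldehyde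
Product: 12 tert-butyl{[(6R)-7-(2-ethenyl-1,2-dimethylcyclopropyl)-6-methylheptyl]oxy}diphenylsilane (all cyclopropane diastereomers)
Conditions: Ph3PCH3Br, KOt-Bu, THF, 0 °C; then 11, 0 °C to rt
Reagents that add atoms: methyltriphenylphosphonium bromide, C[P+](c1ccccc1)(c1ccccc1)c1ccccc1.[Br-]
Why: Wittig methylenation with the small non-stabilised ylide tolerates the quaternary α-carbon and supplies C1.

Step 10
Reactants: 12 tert-butyl{[(6R)-7-(2-ethenyl-1,2-dimethylcyclopropyl)-6-methylheptyl]oxy}diphenylsilane; 13 dioxygen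
Product: 14 (3S,5R)-5-[(2R)-7-[(tert-butyldiphenylsilyl)oxy]-2-methylheptyl]-3-ethenyl-3,5-dimethyl-1,2-dioxolane
Conditions: PhSeSePh (cat.), AIBN (cat.), O2 (1 atm), hν (sunlamp), MeCN–CH2Cl2, 0 °C; then separation of the C3/C5 diastereomers (SiO2, then preparative HPLC)
Reagents that add atoms: none
Why: Light splits PhSeSePh into PhSe radicals that add reversibly to C1 of the vinyl group; the cyclopropylcarbinyl radical at C2 opens by cleaving C3–C5 to the tertiary C5 radical, which captures O2 (O1–C5), and the peroxyl radical then attacks C3 (O2–C3) with β-loss of PhSe, which restores the vinyl group and carries the chain. The closest known reaction type is the phenylselenyl- or phenylthiyl-radical-catalysed oxygenation of vinylcyclopropanes to 3-vinyl-1,2-dioxolanes, applied here to a cyclopropane whose two reacting carbons are both fully substituted. The 1,2-dioxolane closes in a 5-exo-trig mode onto the double bond of the transient allyl selenide. C5 becomes stereogenic when O2 adds to the planar radical and C3 in the chair-like peroxyl closure; the only bias comes from the small difference between CH3 and the C6 chain on C5 and from the remote C7 centre, so the (3S,5R) isomer must be separated from its three diastereomers. The step needs regioselective ring opening, secured by the tertiary (C5) versus primary (C4) radical, and chemoselectivity, secured by a substrate with no other alkene, an inert silyl ether and an O2-saturated medium that traps C5 before other radical paths. All cyclopropane diastereomers of 12 converge because both ring stereocentres are lost in the open radical.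

Step 11
Reactants: 14 (3S,5R)-5-[(2R)-7-[(tert-butyldiphenylsilyl)oxy]-2-methylheptyl]-3-ethenyl-3,5-dimethyl-1,2-dioxolane
Product: 15 (6R)-7-[(3R,5S)-5-ethenyl-3,5-dimethyl-1,2-dioxolan-3-yl]-6-methylheptan-1-ol
Conditions: Bu4NF, THF, 0 °C to rt
Reagents that add atoms: none
Why: Fluoride-driven desilylation frees the primary alcohol, and the di-tertiary dialkyl peroxide, which has no α-hydrogen for base-induced fragmentation, is inert to fluoride.

Step 12
Reactants: 15 (6R)-7-[(3R,5S)-5-ethenyl-3,5-dimethyl-1,2-dioxolan-3-yl]-6-methylheptan-1-ol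
Product: 16 (6R)-7-[(3R,5S)-5-ethenyl-3,5-dimethyl-1,2-dioxolan-3-yl]-6-methylheptanal
Conditions: Dess–Martin periodinane, CH2Cl2, 0 °C to rt
Reagents that add atoms: none
Why: Dess–Martin oxidation is metal-free and non-reducing, so neither the O–O bond nor the vinyl group is at risk.

Step 13
Reactants: 17 (4E)-5-phenylpent-4-en-1-ol; 18 1-phenyl-1H-tetrazole-5-thiol
Product: 19 1-phenyl-5-{[(4E)-5-phenylpent-4-en-1-yl]sulfanyl}-1H-tetrazole
Conditions: PPh3, diisopropyl azodicarboxylate, THF, 0 °C to rt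
Reagents that add atoms: none
Why: Mitsunobu thioetherification of a primary alcohol with the acidic tetrazolethiol proceeds by SN2 displacement of the oxyphosphonium group.

Step 14
Reactants: 19 1-phenyl-5-{[(4E)-5-phenylpent-4-en-1-yl]sulfanyl}-1H-tetrazole
Product: 20 1-phenyl-5-{[(4E)-5-phenylpent-4-en-1-yl]sulfonyl}-1H-tetrazole
Conditions: (NH4)6Mo7O24·4H2O (cat.), 30% aq. H2O2, EtOH, 0 °C to rt
Reagents that add atoms: hydrogen peroxide, OO
Why: Molybdate-catalysed peroxide oxidation takes the sulfide to the sulfone and spares the styrenyl alkene.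

Step 15
Reactants: 16 (6R)-7-[(3R,5S)-5-ethenyl-3,5-dimethyl-1,2-dioxolan-3-yl]-6-methylheptanal; 20 1-phenyl-5-{[(4E)-5-phenylpent-4-en-1-yl]sulfonyl}-1H-tetrazole
Product: 21 (3S,5R)-3-ethenyl-3,5-dimethyl-5-[(2R,7E,11E)-2-methyl-12-phenyldodeca-7,11-dien-1-yl]-1,2-dioxolane
Conditions: 20, KN(SiMe3)2, DME, −60 °C; then 16, −60 °C to rt
Reagents that add atoms: none
Why: Julia–Kocienski olefination of an unbranched aldehyde with the potassium anion of a 1-phenyltetrazolyl sulfone in DME gives the E-alkene C12=C13 through addition, Smiles rearrangement and elimination, and the hindered peroxide should resist the stabilised carbanion at low temperature.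

Step 16
Reactants: 21 (3S,5R)-3-ethenyl-3,5-dimethyl-5-[(2R,7E,11E)-2-methyl-12-phenyldodeca-7,11-dien-1-yl]-1,2-dioxolane
Product: 23 2-[(3R,5R)-3,5-dimethyl-5-[(2R,7E,11E)-2-methyl-12-phenyldodeca-7,11-dien-1-yl]-1,2-dioxolan-3-yl]ethan-1-ol, via B-alkyl-9-borabicyclononane 22 (not isolated)
Conditions: 9-BBN, THF, 0 °C to rt; then NaBO3·4H2O, H2O, rt
Reagents that add atoms: 9-borabicyclo[3.3.1]nonane, B1C2CCCC1CCC2 (boron kept only in 22); sodium perborate, [Na+].[O-]OB=O (oxygen of 23)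
Why: Anti-Markovnikov hydroboration–oxidation works here because 9-BBN attacks a monosubstituted terminal alkene far faster than 1,2-disubstituted or styrenyl alkenes, and perborate oxidises the C–B bond without touching the dialkyl peroxide.

Step 17
Reactants: 23 2-[(3R,5R)-3,5-dimethyl-5-[(2R,7E,11E)-2-methyl-12-phenyldodeca-7,11-dien-1-yl]-1,2-dioxolan-3-yl]ethan-1-ol
Product: 25 2-[(3S,5R)-3,5-dimethyl-5-[(2R,7E,11E)-2-methyl-12-phenyldodeca-7,11-dien-1-yl]-1,2-dioxolan-3-yl]acetic acid, via aldehyde 24 (not isolated)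
Conditions: TEMPO (cat.), PhI(OAc)2, MeCN–H2O, rt
Reagents that add atoms: water, O
Why: Oxoammonium-mediated oxidation (TEMPO/PhI(OAc)2 in aqueous acetonitrile) takes a primary alcohol through the aldehyde hydrate to the acid under near-neutral conditions that spare alkenes and the peroxide and never expose the β-peroxy carbonyl to base.

**Compound list**
1 | hexane-1,6-diol | OCCCCCCO | starting material
2 | 6-[(tert-butyldiphenylsilyl)oxy]hexan-1-ol | OCCCCCCO[Si](c1ccccc1)(c1ccccc1)C(C)(C)C | intermediate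
3 | 6-[(tert-butyldiphenylsilyl)oxy]hexanal | O=CCCCCCO[Si](c1ccccc1)(c1ccccc1)C(C)(C)C | intermediate
4 | 1-(triphenylphosphoranylidene)propan-2-one | CC(=O)C=P(c1ccccc1)(c1ccccc1)c1ccccc1 | starting material
5 | (3E)-9-[(tert-butyldiphenylsilyl)oxy]non-3-en-2-one | CC(=O)/C=C/CCCCCO[Si](c1ccccc1)(c1ccccc1)C(C)(C)C | intermediate
6 | (4R)-9-[(tert-butyldiphenylsilyl)oxy]-4-methylnonan-2-one | C[C@H](CCCCCO[Si](c1ccccc1)(c1ccccc1)C(C)(C)C)CC(C)=O | intermediate
7 | triethyl 2-phosphonopropionate | CCOC(=O)C(C)P(=O)(OCC)OCC | starting material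
8 | ethyl (5R)-10-[(tert-butyldiphenylsilyl)oxy]-2,3,5-trimethyldec-2-enoate (E/Z mixture) | C[C@H](CCCCCO[Si](c1ccccc1)(c1ccccc1)C(C)(C)C)CC(C)=C(C)C(=O)OCC | intermediate
9 | (5R)-10-[(tert-butyldiphenylsilyl)oxy]-2,3,5-trimethyldec-2-en-1-ol (E/Z mixture) | C[C@H](CCCCCO[Si](c1ccccc1)(c1ccccc1)C(C)(C)C)CC(C)=C(C)CO | intermediate
10 | {2-[(2R)-7-[(tert-butyldiphenylsilyl)oxy]-2-methylheptyl]-1,2-dimethylcyclopropyl}methanol (all cyclopropane diastereomers) | C[C@H](CCCCCO[Si](c1ccccc1)(c1ccccc1)C(C)(C)C)CC1(C)CC1(C)CO | intermediate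
11 | 2-[(2R)-7-[(tert-butyldiphenylsilyl)oxy]-2-methylheptyl]-1,2-dimethylcyclopropane-1-carbaldehyde (all cyclopropane diastereomers) | C[C@H](CCCCCO[Si](c1ccccc1)(c1ccccc1)C(C)(C)C)CC1(C)CC1(C)C=O | intermediate
12 | tert-butyl{[(6R)-7-(2-ethenyl-1,2-dimethylcyclopropyl)-6-methylheptyl]oxy}diphenylsilane (all cyclopropane diastereomers) | C[C@H](CCCCCO[Si](c1ccccc1)(c1ccccc1)C(C)(C)C)CC1(C)CC1(C)C=C | intermediate
13 | dioxygen | O=O | starting material
14 | (3S,5R)-5-[(2R)-7-[(tert-butyldiphenylsilyl)oxy]-2-methylheptyl]-3-ethenyl-3,5-dimethyl-1,2-dioxolane | C[C@H](CCCCCO[Si](c1ccccc1)(c1ccccc1)C(C)(C)C)C[C@]1(C)C[C@@](C)(C=C)OO1 | intermediate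
15 | (6R)-7-[(3R,5S)-5-ethenyl-3,5-dimethyl-1,2-dioxolan-3-yl]-6-methylheptan-1-ol | C[C@H](CCCCCO)C[C@]1(C)C[C@@](C)(C=C)OO1 | intermediate
16 | (6R)-7-[(3R,5S)-5-ethenyl-3,5-dimethyl-1,2-dioxolan-3-yl]-6-methylheptanal | C[C@H](CCCCC=O)C[C@]1(C)C[C@@](C)(C=C)OO1 | intermediate
17 | (4E)-5-phenylpent-4-en-1-ol | OCCC/C=C/c1ccccc1 | starting material
18 | 1-phenyl-1H-tetrazole-5-thiol | Sc1nnnn1-c1ccccc1 | starting material
19 | 1-phenyl-5-{[(4E)-5-phenylpent-4-en-1-yl]sulfanyl}-1H-tetrazole | S(CCC/C=C/c1ccccc1)c1nnnn1-c1ccccc1 | intermediate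
20 | 1-phenyl-5-{[(4E)-5-phenylpent-4-en-1-yl]sulfonyl}-1H-tetrazole | O=S(=O)(CCC/C=C/c1ccccc1)c1nnnn1-c1ccccc1 | intermediate
21 | (3S,5R)-3-ethenyl-3,5-dimethyl-5-[(2R,7E,11E)-2-methyl-12-phenyldodeca-7,11-dien-1-yl]-1,2-dioxolane | C[C@H](CCCC/C=C/CC/C=C/c1ccccc1)C[C@]1(C)C[C@@](C)(C=C)OO1 | intermediate
22 | 9-{2-[(3R,5R)-3,5-dimethyl-5-[(2R,7E,11E)-2-methyl-12-phenyldodeca-7,11-dien-1-yl]-1,2-dioxolan-3-yl]ethyl}-9-borabicyclo[3.3.1]nonane (formed and consumed in step 16) | C[C@H](CCCC/C=C/CC/C=C/c1ccccc1)C[C@]1(C)C[C@@](C)(CCB2C3CCCC2CCC3)OO1 | intermediate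
23 | 2-[(3R,5R)-3,5-dimethyl-5-[(2R,7E,11E)-2-methyl-12-phenyldodeca-7,11-dien-1-yl]-1,2-dioxolan-3-yl]ethan-1-ol | C[C@H](CCCC/C=C/CC/C=C/c1ccccc1)C[C@]1(C)C[C@@](C)(CCO)OO1 | intermediate
24 | 2-[(3S,5R)-3,5-dimethyl-5-[(2R,7E,11E)-2-methyl-12-phenyldodeca-7,11-dien-1-yl]-1,2-dioxolan-3-yl]acetaldehyde (formed and consumed in step 17) | C[C@H](CCCC/C=C/CC/C=C/c1ccccc1)C[C@]1(C)C[C@@](C)(CC=O)OO1 | intermediate
25 | 2-[(3S,5R)-3,5-dimethyl-5-[(2R,7E,11E)-2-methyl-12-phenyldodeca-7,11-dien-1-yl]-1,2-dioxolan-3-yl]acetic acid | C[C@H](CCCC/C=C/CC/C=C/c1ccccc1)C[C@]1(C)C[C@@](C)(CC(=O)O)OO1 | target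

**Step count and risks**
Total: 17 steps. Longest linear sequence: 15 steps (steps 1–12, then 15–17); steps 13–14 make the sulfone.

Step 10.
- What may go wrong: the chain may stall at the two fully substituted carbons, with the tertiary peroxyl radical abstracting hydrogen instead of closing. O2 capture and closure may also proceed with almost no facial preference, so little (3S,5R) material is recovered.
- Fallback: it sets out from 6 and comes back at 25, and sets C3 by nucleophilic attack on a peroxycarbenium ion.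
- Mukaiyama aldol addition of 2-(trimethylsilyloxy)propene to 6 (TiCl4, CH2Cl2, −78 °C) would give (6R)-11-[(tert-butyldiphenylsilyl)oxy]-4-hydroxy-4,6-dimethylundecan-2-one F1.
- Acid-catalysed exchange of the tertiary hydroxyl for a hydroperoxy group (H2O2, cat. H2SO4), with closure onto the ketone, gives 5-[(2R)-7-[(tert-butyldiphenylsilyl)oxy]-2-methylheptyl]-3,5-dimethyl-1,2-dioxolan-3-ol F2.
- MeOH/TsOH converts it into tert-butyl{[(6R)-7-(5-methoxy-3,5-dimethyl-1,2-dioxolan-3-yl)-6-methylheptyl]oxy}diphenylsilane F3.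
- TiCl4-promoted replacement of the methoxy group by 1-methoxy-1-(trimethylsilyloxy)ethene is expected to favour attack anti to the larger C5 substituent. After separation from the (3R,5S) diastereomer it should give methyl 2-[(3S,5R)-5-[(2R)-7-[(tert-butyldiphenylsilyl)oxy]-2-methylheptyl]-3,5-dimethyl-1,2-dioxolan-3-yl]acetate F4.
- HF·pyridine then gives methyl 2-[(3S,5R)-5-[(2R)-7-hydroxy-2-methylheptyl]-3,5-dimethyl-1,2-dioxolan-3-yl]acetate F5.
- Dess–Martin periodinane gives methyl 2-[(3S,5R)-3,5-dimethyl-5-[(2R)-2-methyl-7-oxoheptyl]-1,2-dioxolan-3-yl]acetate F6.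
- Julia–Kocienski olefination with 20 gives methyl 2-[(3S,5R)-3,5-dimethyl-5-[(2R,7E,11E)-2-methyl-12-phenyldodeca-7,11-dien-1-yl]-1,2-dioxolan-3-yl]acetate F7, and LiOH in THF–H2O at 0 °C gives 25.
- C5 stays uncontrolled here too, but only two isomers instead of four have to be separated.

Step 16.
- What may go wrong: 9-BBN may also attack the C12=C13 or C16=C17 double bond, or the borane may reduce the O–O bond during the longer time needed at the hindered allylic position.
- Fallback: it sets out from 14 and comes back at 23; the vinyl group is hydroborated before any other alkene is present and C1 is carried as an acetate.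
- 9-BBN then NaBO3·4H2O on 14 gives 2-[(3R,5R)-5-[(2R)-7-[(tert-butyldiphenylsilyl)oxy]-2-methylheptyl]-3,5-dimethyl-1,2-dioxolan-3-yl]ethan-1-ol F8.
- Ac2O/pyridine gives 2-[(3R,5R)-5-[(2R)-7-[(tert-butyldiphenylsilyl)oxy]-2-methylheptyl]-3,5-dimethyl-1,2-dioxolan-3-yl]ethyl acetate F9.
- HF·pyridine gives 2-[(3R,5R)-5-[(2R)-7-hydroxy-2-methylheptyl]-3,5-dimethyl-1,2-dioxolan-3-yl]ethyl acetate F10.
- Dess–Martin periodinane gives 2-[(3R,5R)-3,5-dimethyl-5-[(2R)-2-methyl-7-oxoheptyl]-1,2-dioxolan-3-yl]ethyl acetate F11.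
- Julia–Kocienski olefination with 20 gives 2-[(3R,5R)-3,5-dimethyl-5-[(2R,7E,11E)-2-methyl-12-phenyldodeca-7,11-dien-1-yl]-1,2-dioxolan-3-yl]ethyl acetate F12.
- K2CO3 in MeOH frees 23, which enters step 17.

Step 5.
- What may go wrong: the hindered phosphonate anion may enolise the methyl ketone and add slowly, leaving the olefination incomplete, and base may move the new double bond out of conjugation.
- Fallback: it sets out from 6 and comes back at 11, and builds the cyclopropane by carbene addition to a 1,1-disubstituted alkene.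
- Wittig methylenation of 6 (Ph3PCH3Br, KOt-Bu, THF) gives tert-butyl{[(6R)-6,8-dimethylnon-8-en-1-yl]oxy}diphenylsilane F13.
- Dibromocarbene addition (CHBr3, KOt-Bu, pentane, 0 °C) gives tert-butyl{[(6R)-7-(2,2-dibromo-1-methylcyclopropyl)-6-methylheptyl]oxy}diphenylsilane F14.
- Bromine–lithium exchange with n-BuLi at −95 °C and trapping with MeI gives tert-butyl{[(6R)-7-(2-bromo-1,2-dimethylcyclopropyl)-6-methylheptyl]oxy}diphenylsilane F15.
- A second exchange with t-BuLi at −78 °C and formylation with DMF gives 11.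

**Further compounds**
F1 | step 10 | (6R)-11-[(tert-butyldiphenylsilyl)oxy]-4-hydroxy-4,6-dimethylundecan-2-one (C4 epimers) | C[C@H](CCCCCO[Si](c1ccccc1)(c1ccccc1)C(C)(C)C)CC(C)(O)CC(C)=O
F2 | step 10 | 5-[(2R)-7-[(tert-butyldiphenylsilyl)oxy]-2-methylheptyl]-3,5-dimethyl-1,2-dioxolan-3-ol (ring diastereomers) | C[C@H](CCCCCO[Si](c1ccccc1)(c1ccccc1)C(C)(C)C)CC1(C)CC(C)(O)OO1
F3 | step 10 | tert-butyl{[(6R)-7-(5-methoxy-3,5-dimethyl-1,2-dioxolan-3-yl)-6-methylheptyl]oxy}diphenylsilane (ring diastereomers) | C[C@H](CCCCCO[Si](c1ccccc1)(c1ccccc1)C(C)(C)C)CC1(C)CC(C)(OC)OO1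
F4 | step 10 | methyl 2-[(3S,5R)-5-[(2R)-7-[(tert-butyldiphenylsilyl)oxy]-2-methylheptyl]-3,5-dimethyl-1,2-dioxolan-3-yl]acetate | C[C@H](CCCCCO[Si](c1ccccc1)(c1ccccc1)C(C)(C)C)C[C@]1(C)C[C@@](C)(CC(=O)OC)OO1
F5 | step 10 | methyl 2-[(3S,5R)-5-[(2R)-7-hydroxy-2-methylheptyl]-3,5-dimethyl-1,2-dioxolan-3-yl]acetate | C[C@H](CCCCCO)C[C@]1(C)C[C@@](C)(CC(=O)OC)OO1
F6 | step 10 | methyl 2-[(3S,5R)-3,5-dimethyl-5-[(2R)-2-methyl-7-oxoheptyl]-1,2-dioxolan-3-yl]acetate | C[C@H](CCCCC=O)C[C@]1(C)C[C@@](C)(CC(=O)OC)OO1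
F7 | step 10 | methyl 2-[(3S,5R)-3,5-dimethyl-5-[(2R,7E,11E)-2-methyl-12-phenyldodeca-7,11-dien-1-yl]-1,2-dioxolan-3-yl]acetate | C[C@H](CCCC/C=C/CC/C=C/c1ccccc1)C[C@]1(C)C[C@@](C)(CC(=O)OC)OO1
F8 | step 16 | 2-[(3R,5R)-5-[(2R)-7-[(tert-butyldiphenylsilyl)oxy]-2-methylheptyl]-3,5-dimethyl-1,2-dioxolan-3-yl]ethan-1-ol | C[C@H](CCCCCO[Si](c1ccccc1)(c1ccccc1)C(C)(C)C)C[C@]1(C)C[C@@](C)(CCO)OO1
F9 | step 16 | 2-[(3R,5R)-5-[(2R)-7-[(tert-butyldiphenylsilyl)oxy]-2-methylheptyl]-3,5-dimethyl-1,2-dioxolan-3-yl]ethyl acetate | C[C@H](CCCCCO[Si](c1ccccc1)(c1ccccc1)C(C)(C)C)C[C@]1(C)C[C@@](C)(CCOC(C)=O)OO1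
F10 | step 16 | 2-[(3R,5R)-5-[(2R)-7-hydroxy-2-methylheptyl]-3,5-dimethyl-1,2-dioxolan-3-yl]ethyl acetate | C[C@H](CCCCCO)C[C@]1(C)C[C@@](C)(CCOC(C)=O)OO1
F11 | step 16 | 2-[(3R,5R)-3,5-dimethyl-5-[(2R)-2-methyl-7-oxoheptyl]-1,2-dioxolan-3-yl]ethyl acetate | C[C@H](CCCCC=O)C[C@]1(C)C[C@@](C)(CCOC(C)=O)OO1
F12 | step 16 | 2-[(3R,5R)-3,5-dimethyl-5-[(2R,7E,11E)-2-methyl-12-phenyldodeca-7,11-dien-1-yl]-1,2-dioxolan-3-yl]ethyl acetate | C[C@H](CCCC/C=C/CC/C=C/c1ccccc1)C[C@]1(C)C[C@@](C)(CCOC(C)=O)OO1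
F13 | step 5 | tert-butyl{[(6R)-6,8-dimethylnon-8-en-1-yl]oxy}diphenylsilane | C[C@H](CCCCCO[Si](c1ccccc1)(c1ccccc1)C(C)(C)C)CC(C)=C
F14 | step 5 | tert-butyl{[(6R)-7-(2,2-dibromo-1-methylcyclopropyl)-6-methylheptyl]oxy}diphenylsilane (cyclopropane epimers) | C[C@H](CCCCCO[Si](c1ccccc1)(c1ccccc1)C(C)(C)C)CC1(C)CC1(Br)Br
F15 | step 5 | tert-butyl{[(6R)-7-(2-bromo-1,2-dimethylcyclopropyl)-6-methylheptyl]oxy}diphenylsilane (cyclopropane diastereomers) | C[C@H](CCCCCO[Si](c1ccccc1)(c1ccccc1)C(C)(C)C)CC1(C)CC1(C)Br
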